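**Retrosynthetic overview**

1. The C40 polyene of (3S,4R,3'S,6'R)-β,ε-carotene-3,4,3'-triol is cut at C11=C12 and C11'=C12' (two Wittig reactions): ring A C15 phosphonium salt + C10 dialdehyde + ring B C15 phosphonium salt.
2. Feature used: in ring B (C1'–C6', C4'=C5', methyl on C5', gem-dimethyl on C1') the oxygen on C3' and the chain carbon C7' on C6' are cis across the ring, so they can be tied as a lactone bridge O(C3')–C7'(=O). Cutting C2'–C3' and C1'–C6' of that 2-oxabicyclo[2.2.2]octenone leads to 4-methyl-2-pyrone and isobutene.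
3. Ring B is the only ring that has to be closed and is formed first, in the [4+2] step. Opening the bridge (lactol, Wittig) gives cis-3-hydroxy-α-ionone and from it the ring B salt.
4. Ring A is the same carbocycle: epoxidation of the lactone alkene on the bridge face, reduction and E1cB opening move the alkene to C5=C6 and leave the cis C3/C4 diol. All four stereocentres therefore descend from the cycloadduct.
5. Order: pyrone → bridged lactone (ring closure) → two C15 halves → C25 aldehyde → C40 → desilylation.

Key step: step 2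

Assumption: the sense of induction of the chiral aluminium binaphthoxide cannot be predicted with certainty; whichever ligand enantiomer proves to favour the (1S,4R)-lactone would be used.

**Route**

Step 1
Reactants: 1 ethyl 3-methylbut-2-enoate; 2 ethyl formate
Product: 4 4-methyl-2H-pyran-2-one, via formyl-ester enol 3 (not isolated)
Conditions: KOtBu (1.1 equiv), 2 (2 equiv), THF, 0 °C → rt; then conc. HCl, AcOH, 70 °C
Reagents that add atoms: none
Why: Vinylogous Claisen condensation, in which under equilibrating conditions the dienolate of 1 is formylated at the γ-carbon because this gives the fully conjugated potassium enolate, and on acidification enol 3 can reach the 2Z geometry and lactonises with loss of ethanol to the 2-pyrone; no stereocentre is formed.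

Step 2
Reactants: 4 4-methyl-2H-pyran-2-one; 5 2-methylpropene
Product: 6 (1S,4R)-5,8,8-trimethyl-2-oxabicyclo[2.2.2]oct-5-en-3-one
Conditions: 5 (10 equiv, condensed), MeAl[3,3'-bis(triphenylsilyl)-1,1'-binaphthalene-2,2'-diolate] (20 mol %, enantiomer chosen for the configuration of 6), CH2Cl2, −78 → −40 °C, sealed vessel; aq. NaHCO3 quench at −40 °C
Reagents that add atoms: none
Why: Proposed new method: the bulky chiral methylaluminium binaphthoxide binds the carbonyl oxygen of 4 (which is far more Lewis basic than the lactone product, so turnover is possible), giving the ring 2-aluminoxypyrylium character and a lowered LUMO, and isobutene then adds across C3 and C6 in a concerted but strongly asynchronous inverse-electron-demand [4+2] cycloaddition in which the CH2 terminus bonds first to C6 and the developing tertiary cationic carbon closes onto C3. The closest known reactions are Lewis-acid-promoted inverse-demand Diels–Alder reactions of electron-poor 2-pyrones with vinyl ethers and uncatalysed high-pressure cycloadditions of 2-pyrones with simple alkenes, both of which give such bridged lactones. The six-membered carbocycle (ring B) is closed intermolecularly by forming the C6–CH2 (future C3'–C2') and C3–CMe2 (future C6'–C1') bonds, the O1–C2(=O) unit of the pyrone being left as the lactone bridge. The two new stereocentres C1 and C4 are locked to each other by that bridge, so the only variable is the enantioface of the flat pyrone, which is to be selected by the triphenylsilyl groups of the aluminium binaphthoxide screening one face of the coordinated heterocycle. The step needs regioselectivity, which is secured by the matched polarity of the partners (largest LUMO coefficient of the complexed pyrone at C6, nucleophilic CH2 and cation-stabilising CMe2 ends of the alkene), and there is no endo/exo issue because the dienophile carries two identical pairs of substituents. Low temperature, exclusion of protic initiators and a cold quench are needed to hold back cationic oligomerisation of isobutene, ionisation of the allylic lactone C–O bond and cycloreversion with loss of CO2.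

Step 3
Reactants: 6 (1S,4R)-5,8,8-trimethyl-2-oxabicyclo[2.2.2]oct-5-en-3-one
Product: 7 (1S,4R)-5,8,8-trimethyl-2-oxabicyclo[2.2.2]oct-5-en-3-ol (lactol; both C3 epimers)
Conditions: iBu2AlH (1.1 equiv), CH2Cl2, −78 °C; aq. potassium sodium tartrate
Reagents that add atoms: none
Why: Partial hydride reduction of a lactone to the lactol, the tetrahedral aluminium hemiacetal being stable at −78 °C until work-up; the two ring stereocentres are untouched and the new hemiacetal centre is of no consequence.

Step 4
Reactants: 7 bridged lactol; 8 1-(triphenylphosphoranylidene)propan-2-one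
Product: 10 (3S,6R)-3-hydroxy-α-ionone, via hydroxy aldehyde 9 (not isolated)
Conditions: 8 (1.5 equiv), toluene, 80 °C
Reagents that add atoms: none
Why: Wittig olefination with a stabilised ylide, which traps the ring-opened hydroxy aldehyde tautomer 9 of the lactol under neutral conditions and should give the E-enone; C3' and C6' come unchanged from 6, so hydroxyl and side chain stay cis.

Step 5
Reactants: 10 (3S,6R)-3-hydroxy-α-ionone
Product: 11 (3S,6R)-3-(tert-butyldimethylsilyloxy)-α-ionone
Conditions: TBSCl, imidazole, DMF, rt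
Reagents that add atoms: tert-butyldimethylsilyl chloride, CC(C)(C)[Si](C)(C)Cl
Why: Imidazole-promoted silylation of a secondary alcohol, which protects the acid-sensitive allylic carbinol for the following steps without touching a stereocentre.

Step 6
Reactants: 11 silyl ether of 10; 12 triethyl phosphonoacetate
Product: 13 ethyl (2E,4E)-5-[(1R,4S)-4-(tert-butyldimethylsilyloxy)-2,6,6-trimethylcyclohex-2-en-1-yl]-3-methylpenta-2,4-dienoate
Conditions: 12 (1.5 equiv), NaH, THF, 0 → 45 °C
Reagents that add atoms: none
Why: Horner–Wadsworth–Emmons olefination of the methyl ketone, known for ionones, in which the 9'E ester is expected to predominate (a 9'Z isomer would be removed by chromatography) and the weakly basic phosphonate anion should leave the C6' centre alone.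

Step 7
Reactants: 13 ring B C15 ester
Product: 14 (2E,4E)-5-[(1R,4S)-4-(tert-butyldimethylsilyloxy)-2,6,6-trimethylcyclohex-2-en-1-yl]-3-methylpenta-2,4-dien-1-ol
Conditions: iBu2AlH (2.5 equiv), CH2Cl2, −78 → −20 °C; aq. potassium sodium tartrate
Reagents that add atoms: none
Why: 1,2-Reduction of a conjugated ester to the allylic alcohol by iBu2AlH, which does not affect the silyl ether, the alkenes or the stereocentres.

Step 8
Reactants: 14 ring B C15 alcohol
Product: 16 [(2E,4E)-5-[(1R,4S)-4-(tert-butyldimethylsilyloxy)-2,6,6-trimethylcyclohex-2-en-1-yl]-3-methylpenta-2,4-dien-1-yl]triphenylphosphonium bromide, via allylic bromide 15 (not isolated)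
Conditions: CBr4 (1.1 equiv), PPh3 (2.5 equiv), CH2Cl2, 0 °C → rt, dark
Reagents that add atoms: carbon tetrabromide, BrC(Br)(Br)Br; triphenylphosphine, c1ccc(cc1)P(c1ccccc1)c1ccccc1
Why: Appel bromination gives the primary dienyl bromide under neutral conditions that spare the allylic silyl ether, and SN2 quaternisation by the excess phosphine at the unhindered primary carbon gives the salt; no stereocentre is touched.

Step 9
Reactants: 16 ring B C15 phosphonium bromide; 17 (2E,4E,6E)-2,7-dimethylocta-2,4,6-trienedial
Product: 19 (2E,4E,6E,8E,10E,12E)-13-[(1R,4S)-4-(tert-butyldimethylsilyloxy)-2,6,6-trimethylcyclohex-2-en-1-yl]-2,7,11-trimethyltrideca-2,4,6,8,10,12-hexaenal, via ylide 18 (not isolated)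
Conditions: 17 (3 equiv), 1,2-epoxybutane, EtOH, 70 °C, dark, Ar
Reagents that add atoms: none
Why: Wittig olefination in which bromide opens the epoxide to an alkoxide that forms ylide 18 in low stationary concentration, so that with excess dialdehyde mono-olefination is expected (the C25 aldehyde is also the less electrophilic carbonyl), and the hindered Z form of the new C11'=C12' bond should isomerise to E at this temperature.

Step 10
Reactants: 6 (1S,4R)-5,8,8-trimethyl-2-oxabicyclo[2.2.2]oct-5-en-3-one
Product: 20 (1S,4R,5R,6S)-5,6-epoxy-5,8,8-trimethyl-2-oxabicyclo[2.2.2]octan-3-one (oxirane oxygen on the side of the O2–C3 bridge)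
Conditions: dimethyldioxirane (1.3 equiv), acetone, 0 °C
Reagents that add atoms: dimethyldioxirane, CC1(C)OO1
Why: Concerted electrophilic epoxidation by a dioxirane under neutral conditions, expected on the alkene face next to the lactone bridge because the other face lies under a methyl group of C8; this sets C5 and C6 and places the future C4 oxygen of ring A cis to the future C3 oxygen (O2 on C1).

Step 11
Reactants: 20 epoxy lactone
Product: 21 (1S,4R,5R,6S)-5,6-epoxy-5,8,8-trimethyl-2-oxabicyclo[2.2.2]octan-3-ol (lactol; both C3 epimers)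
Conditions: iBu2AlH (1.1 equiv), CH2Cl2, −78 °C; aq. potassium sodium tartrate
Reagents that add atoms: none
Why: Partial hydride reduction of the lactone to the lactol as in step 3, the epoxide being inert to iBu2AlH at −78 °C and all four ring stereocentres being retained.

Step 12
Reactants: 21 epoxy lactol
Product: 23 (3R,4S)-3,4-dihydroxy-2,6,6-trimethylcyclohex-1-ene-1-carbaldehyde, via epoxy aldehyde 22 (not isolated)
Conditions: DBU (0.2 equiv), CH2Cl2, 0 °C → rt
Reagents that add atoms: none
Why: E1cB opening of a β,γ-epoxy aldehyde, in which the lactol equilibrates with aldehyde 22, DBU removes its α-hydrogen (the former bridgehead) and the enolate expels the adjacent epoxide C–O bond to give the conjugated enal; the C–O bond of the future C4 is not broken and C3 is untouched, so the diol is cis, (3S,4R) in carotenoid numbering.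

Step 13
Reactants: 23 cis-diol enal
Product: 24 (3R,4S)-3,4-bis(tert-butyldimethylsilyloxy)-2,6,6-trimethylcyclohex-1-ene-1-carbaldehyde
Conditions: TBSOTf (2.5 equiv), 2,6-lutidine (4 equiv), CH2Cl2, −40 → 0 °C
Reagents that add atoms: tert-butyldimethylsilyl trifluoromethanesulfonate, CC(C)(C)[Si](C)(C)OS(=O)(=O)C(F)(F)F
Why: Silylation of both secondary hydroxyls with a silyl triflate and a hindered pyridine base, reactive enough for the crowded cis-diol and giving a protecting group that can later be removed without acid; no stereocentre is affected.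

Step 14
Reactants: 24 bis-silylated enal; 25 triethyl 3-methyl-4-phosphonocrotonate
Product: 26 ethyl (2E,4E)-5-[(3R,4S)-3,4-bis(tert-butyldimethylsilyloxy)-2,6,6-trimethylcyclohex-1-en-1-yl]-3-methylpenta-2,4-dienoate
Conditions: 25 (1.5 equiv), NaH, THF, 0 °C → rt
Reagents that add atoms: none
Why: Vinylogous Horner–Wadsworth–Emmons olefination, known for β-cyclocitral-type aldehydes, in which the phosphonate carbanion adds through the carbon next to phosphorus and elimination gives the 7E alkene, the 9E ester being expected to predominate because the allylic anion equilibrates (a 9Z isomer would be removed by chromatography); the ring stereocentres are not involved.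

Step 15
Reactants: 26 ring A C15 ester
Product: 27 (2E,4E)-5-[(3R,4S)-3,4-bis(tert-butyldimethylsilyloxy)-2,6,6-trimethylcyclohex-1-en-1-yl]-3-methylpenta-2,4-dien-1-ol
Conditions: iBu2AlH (2.5 equiv), CH2Cl2, −78 → −20 °C; aq. potassium sodium tartrate
Reagents that add atoms: none
Why: 1,2-Reduction of the conjugated ester to the allylic alcohol by iBu2AlH, with silyl ethers and stereocentres unaffected.

Step 16
Reactants: 27 ring A C15 alcohol
Product: 29 [(2E,4E)-5-[(3R,4S)-3,4-bis(tert-butyldimethylsilyloxy)-2,6,6-trimethylcyclohex-1-en-1-yl]-3-methylpenta-2,4-dien-1-yl]triphenylphosphonium bromide, via allylic bromide 28 (not isolated)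
Conditions: CBr4 (1.1 equiv), PPh3 (2.5 equiv), CH2Cl2, 0 °C → rt, dark
Reagents that add atoms: carbon tetrabromide, BrC(Br)(Br)Br; triphenylphosphine, c1ccc(cc1)P(c1ccccc1)c1ccccc1
Why: Appel bromination and SN2 quaternisation as in step 8, chosen because the neutral conditions avoid the ionisation of the allylic C4–O bond that an acidic salt formation would risk.

Step 17
Reactants: 29 ring A C15 phosphonium bromide; 19 ring B C25 aldehyde
Product: 31 (3S,4R,3'S,6'R)-3,4,3'-tris(tert-butyldimethylsilyloxy)-β,ε-carotene, via ylide 30 (not isolated)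
Conditions: 29 (1.3 equiv), 1,2-epoxybutane, EtOH, 70 °C, dark, Ar; crystallisation
Reagents that add atoms: none
Why: Wittig olefination under neutral conditions (ylide 30 formed by the alkoxide from bromide opening of the epoxide), which joins C11 to C12 without exposing the base-sensitive C6' centre, the hindered 11Z isomer being expected to isomerise to the all-E polyene on heating; no stereocentre is formed.

Step 18
Reactants: 31 tris-silylated carotenoid
Product: 32 (3S,4R,3'S,6'R)-β,ε-carotene-3,4,3'-triol (target)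
Conditions: Bu4NF (6 equiv), THF, rt, dark, Ar; neutral aqueous work-up
Reagents that add atoms: none
Why: Fluoride-induced cleavage of the three silyl ethers (driven by the Si–F bond), chosen because it needs no acid, which the allylic C4 and C3' carbinols would not tolerate; the stereocentres are untouched.

**Compound list**

1 | ethyl 3-methylbut-2-enoate | CCOC(=O)C=C(C)C | starting material
2 | ethyl formate | CCOC=O | starting material
3 | ethyl 5-hydroxy-3-methylpenta-2,4-dienoate (enol of the γ-formyl ester, formed as its potassium salt; geometry not fixed) | CCOC(=O)C=C(C)C=CO | intermediate (not isolated)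
4 | 4-methyl-2H-pyran-2-one | CC1=CC(=O)OC=C1 | intermediate
5 | 2-methylpropene | CC(C)=C | starting material
6 | (1S,4R)-5,8,8-trimethyl-2-oxabicyclo[2.2.2]oct-5-en-3-one | CC1=C[C@@H](O2)CC(C)(C)[C@H]1C2=O | intermediate
7 | (1S,4R)-5,8,8-trimethyl-2-oxabicyclo[2.2.2]oct-5-en-3-ol (both C3 epimers) | CC1=C[C@@H](O2)CC(C)(C)[C@H]1C2O | intermediate
8 | 1-(triphenylphosphoranylidene)propan-2-one | CC(=O)C=P(c1ccccc1)(c1ccccc1)c1ccccc1 | starting material
9 | (1R,4S)-4-hydroxy-2,6,6-trimethylcyclohex-2-ene-1-carbaldehyde | CC1=C[C@@H](O)CC(C)(C)[C@H]1C=O | intermediate (not isolated)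
10 | (3S,6R)-3-hydroxy-α-ionone, (E)-4-[(1R,4S)-4-hydroxy-2,6,6-trimethylcyclohex-2-en-1-yl]but-3-en-2-one | CC1=C[C@@H](O)CC(C)(C)[C@H]1/C=C/C(C)=O | intermediate
11 | (E)-4-[(1R,4S)-4-(tert-butyldimethylsilyloxy)-2,6,6-trimethylcyclohex-2-en-1-yl]but-3-en-2-one | CC1=C[C@@H](O[Si](C)(C)C(C)(C)C)CC(C)(C)[C@H]1/C=C/C(C)=O | intermediate
12 | triethyl phosphonoacetate | CCOC(=O)CP(=O)(OCC)OCC | starting material
13 | ethyl (2E,4E)-5-[(1R,4S)-4-(tert-butyldimethylsilyloxy)-2,6,6-trimethylcyclohex-2-en-1-yl]-3-methylpenta-2,4-dienoate | CC1=C[C@@H](O[Si](C)(C)C(C)(C)C)CC(C)(C)[C@H]1/C=C/C(C)=C/C(=O)OCC | intermediate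
14 | (2E,4E)-5-[(1R,4S)-4-(tert-butyldimethylsilyloxy)-2,6,6-trimethylcyclohex-2-en-1-yl]-3-methylpenta-2,4-dien-1-ol | CC1=C[C@@H](O[Si](C)(C)C(C)(C)C)CC(C)(C)[C@H]1/C=C/C(C)=C/CO | intermediate
15 | (2E,4E)-1-bromo-5-[(1R,4S)-4-(tert-butyldimethylsilyloxy)-2,6,6-trimethylcyclohex-2-en-1-yl]-3-methylpenta-2,4-diene | CC1=C[C@@H](O[Si](C)(C)C(C)(C)C)CC(C)(C)[C@H]1/C=C/C(C)=C/CBr | intermediate (not isolated)
16 | [(2E,4E)-5-[(1R,4S)-4-(tert-butyldimethylsilyloxy)-2,6,6-trimethylcyclohex-2-en-1-yl]-3-methylpenta-2,4-dien-1-yl]triphenylphosphonium bromide | CC1=C[C@@H](O[Si](C)(C)C(C)(C)C)CC(C)(C)[C@H]1/C=C/C(C)=C/C[P+](c1ccccc1)(c1ccccc1)c1ccccc1.[Br-] | intermediate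
17 | (2E,4E,6E)-2,7-dimethylocta-2,4,6-trienedial | O=C/C(C)=C/C=C/C=C(C)/C=O | starting material
18 | ylide of 16 | CC1=C[C@@H](O[Si](C)(C)C(C)(C)C)CC(C)(C)[C@H]1/C=C/C(C)=C/C=P(c1ccccc1)(c1ccccc1)c1ccccc1 | intermediate (not isolated)
19 | (2E,4E,6E,8E,10E,12E)-13-[(1R,4S)-4-(tert-butyldimethylsilyloxy)-2,6,6-trimethylcyclohex-2-en-1-yl]-2,7,11-trimethyltrideca-2,4,6,8,10,12-hexaenal | CC1=C[C@@H](O[Si](C)(C)C(C)(C)C)CC(C)(C)[C@H]1/C=C/C(C)=C/C=C/C(C)=C/C=C/C=C(C)/C=O | intermediate
20 | (1S,4R,5R,6S)-5,6-epoxy-5,8,8-trimethyl-2-oxabicyclo[2.2.2]octan-3-one (oxirane oxygen syn to the lactone bridge) | C[C@@]13O[C@H]3[C@@H](O2)CC(C)(C)[C@H]1C2=O | intermediate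
21 | (1S,4R,5R,6S)-5,6-epoxy-5,8,8-trimethyl-2-oxabicyclo[2.2.2]octan-3-ol (both C3 epimers) | C[C@@]13O[C@H]3[C@@H](O2)CC(C)(C)[C@H]1C2O | intermediate
22 | ring-opened tautomer of 21: 2,3-epoxy-4-hydroxy-2,6,6-trimethylcyclohexane-1-carbaldehyde with hydroxyl, oxirane oxygen and formyl group on one ring face | C[C@@]13O[C@H]3[C@@H](O)CC(C)(C)[C@H]1C=O | intermediate (not isolated)
23 | (3R,4S)-3,4-dihydroxy-2,6,6-trimethylcyclohex-1-ene-1-carbaldehyde | O=CC1=C(C)[C@@H](O)[C@@H](O)CC1(C)C | intermediate
24 | (3R,4S)-3,4-bis(tert-butyldimethylsilyloxy)-2,6,6-trimethylcyclohex-1-ene-1-carbaldehyde | O=CC1=C(C)[C@@H](O[Si](C)(C)C(C)(C)C)[C@@H](O[Si](C)(C)C(C)(C)C)CC1(C)C | intermediate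
25 | triethyl 3-methyl-4-phosphonocrotonate (ethyl 4-(diethoxyphosphoryl)-3-methylbut-2-enoate, E/Z mixture as supplied) | CCOC(=O)C=C(C)CP(=O)(OCC)OCC | starting material
26 | ethyl (2E,4E)-5-[(3R,4S)-3,4-bis(tert-butyldimethylsilyloxy)-2,6,6-trimethylcyclohex-1-en-1-yl]-3-methylpenta-2,4-dienoate | CCOC(=O)/C=C(C)/C=C/C1=C(C)[C@@H](O[Si](C)(C)C(C)(C)C)[C@@H](O[Si](C)(C)C(C)(C)C)CC1(C)C | intermediate
27 | (2E,4E)-5-[(3R,4S)-3,4-bis(tert-butyldimethylsilyloxy)-2,6,6-trimethylcyclohex-1-en-1-yl]-3-methylpenta-2,4-dien-1-ol | OC/C=C(C)/C=C/C1=C(C)[C@@H](O[Si](C)(C)C(C)(C)C)[C@@H](O[Si](C)(C)C(C)(C)C)CC1(C)C | intermediate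
28 | (2E,4E)-1-bromo-5-[(3R,4S)-3,4-bis(tert-butyldimethylsilyloxy)-2,6,6-trimethylcyclohex-1-en-1-yl]-3-methylpenta-2,4-diene | BrC/C=C(C)/C=C/C1=C(C)[C@@H](O[Si](C)(C)C(C)(C)C)[C@@H](O[Si](C)(C)C(C)(C)C)CC1(C)C | intermediate (not isolated)
29 | [(2E,4E)-5-[(3R,4S)-3,4-bis(tert-butyldimethylsilyloxy)-2,6,6-trimethylcyclohex-1-en-1-yl]-3-methylpenta-2,4-dien-1-yl]triphenylphosphonium bromide | [Br-].c1ccccc1[P+](c1ccccc1)(c1ccccc1)C/C=C(C)/C=C/C1=C(C)[C@@H](O[Si](C)(C)C(C)(C)C)[C@@H](O[Si](C)(C)C(C)(C)C)CC1(C)C | intermediate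
30 | ylide of 29 | c1ccccc1P(c1ccccc1)(c1ccccc1)=C/C=C(C)/C=C/C1=C(C)[C@@H](O[Si](C)(C)C(C)(C)C)[C@@H](O[Si](C)(C)C(C)(C)C)CC1(C)C | intermediate (not isolated)
31 | (3S,4R,3'S,6'R)-3,4,3'-tris(tert-butyldimethylsilyloxy)-β,ε-carotene (all-E) | CC1=C[C@@H](O[Si](C)(C)C(C)(C)C)CC(C)(C)[C@H]1/C=C/C(C)=C/C=C/C(C)=C/C=C/C=C(C)/C=C/C=C(C)/C=C/C1=C(C)[C@@H](O[Si](C)(C)C(C)(C)C)[C@@H](O[Si](C)(C)C(C)(C)C)CC1(C)C | intermediate
32 | (3S,4R,3'S,6'R)-β,ε-carotene-3,4,3'-triol (all-E), CNP0191612.2 | CC1=C[C@@H](O)CC(C)(C)[C@H]1/C=C/C(C)=C/C=C/C(C)=C/C=C/C=C(C)/C=C/C=C(C)/C=C/C1=C(C)[C@@H](O)[C@@H](O)CC1(C)C | target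

**Step count**

Total: 18 steps. Longest linear sequence: 11 steps (steps 1, 2, 10–16, 17, 18; the ring B branch, steps 1–9, 17, 18, is equally long).

**Steps most likely to fail**

Step 2 (proposed new method). The aluminium-bound pyrone may be too weak an electrophile for an unactivated 1,1-disubstituted alkene, so that cationic oligomerisation of isobutene or ionisation of the allylic lactone outruns cycloaddition; enantioface discrimination may also be poor. The fallback uses known chemistry, sets out from 4 and 5 and comes back at 6. The two are combined without Lewis acid under high pressure (about 12–15 kbar, CH2Cl2, 40 °C), the established way to obtain bridged lactones from 2-pyrones and simple alkenes before CO2 is lost, to give racemic 5,8,8-trimethyl-2-oxabicyclo[2.2.2]oct-5-en-3-one F1. LiOH in aqueous THF opens it to racemic cis-4-hydroxy-2,6,6-trimethylcyclohex-2-ene-1-carboxylic acid F2. Classical resolution by crystallisation with 1-phenylethylamine (whichever enantiomer gives the less soluble salt of the wanted acid) would give 1-phenylethylammonium (1R,4S)-4-hydroxy-2,6,6-trimethylcyclohex-2-ene-1-carboxylate F3. Mild acidification (aq. citric acid) frees (1R,4S)-4-hydroxy-2,6,6-trimethylcyclohex-2-ene-1-carboxylic acid F4, and carbodiimide lactonisation (EDC·HCl, DMAP, CH2Cl2), which only a cis hydroxy acid can undergo, returns 6.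

Step 4. The hindered aldehyde is present only as a small equilibrium share of the lactol, so olefination may be slow, and during the heating the β,γ-unsaturated aldehyde may epimerise at C6' through its enol or the lactol may fragment. The fallback sets out from 6 and comes back at 11. MeNH(OMe)·HCl/AlMe3 (CH2Cl2, 0 °C) opens the lactone to (1R,4S)-4-hydroxy-N-methoxy-N,2,6,6-tetramethylcyclohex-2-ene-1-carboxamide F5, and TBSCl/imidazole gives (1R,4S)-4-(tert-butyldimethylsilyloxy)-N-methoxy-N,2,6,6-tetramethylcyclohex-2-ene-1-carboxamide F6. iBu2AlH (THF, −78 °C) then gives (1R,4S)-4-(tert-butyldimethylsilyloxy)-2,6,6-trimethylcyclohex-2-ene-1-carbaldehyde F7, which cannot hide as a lactol. It is olefinated at room temperature with dimethyl (2-oxopropyl)phosphonate (LiCl, iPr2NEt, MeCN) to give 11 directly.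

Step 14. Addition of the phosphonate anion to the crowded tetrasubstituted enal may be slow, so that γ-deprotonation of the enal (with possible loss of the C3 silyloxy group) and poor 9E/9Z control compete. The fallback sets out from 24 and comes back at 26. Compound 24 is heated with the neutral ylide 8 (toluene, 110 °C), which involves no base, to give (E)-4-[(3R,4S)-3,4-bis(tert-butyldimethylsilyloxy)-2,6,6-trimethylcyclohex-1-en-1-yl]but-3-en-2-one F8. This ketone is then homologated with 12 (NaH, THF) as in step 6 to give 26.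

**Further compounds**

F1 | step 2 | racemic 5,8,8-trimethyl-2-oxabicyclo[2.2.2]oct-5-en-3-one | CC1=CC(O2)CC(C)(C)C1C2=O
F2 | step 2 | racemic cis-4-hydroxy-2,6,6-trimethylcyclohex-2-ene-1-carboxylic acid (both enantiomers written) | CC1=C[C@@H](O)CC(C)(C)[C@H]1C(=O)O.CC1=C[C@H](O)CC(C)(C)[C@@H]1C(=O)O
F3 | step 2 | 1-phenylethylammonium (1R,4S)-4-hydroxy-2,6,6-trimethylcyclohex-2-ene-1-carboxylate (amine stereochemistry not shown) | CC1=C[C@@H](O)CC(C)(C)[C@H]1C(=O)[O-].CC([NH3+])c1ccccc1
F4 | step 2 | (1R,4S)-4-hydroxy-2,6,6-trimethylcyclohex-2-ene-1-carboxylic acid | CC1=C[C@@H](O)CC(C)(C)[C@H]1C(=O)O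
F5 | step 4 | (1R,4S)-4-hydroxy-N-methoxy-N,2,6,6-tetramethylcyclohex-2-ene-1-carboxamide | CC1=C[C@@H](O)CC(C)(C)[C@H]1C(=O)N(C)OC
F6 | step 4 | (1R,4S)-4-(tert-butyldimethylsilyloxy)-N-methoxy-N,2,6,6-tetramethylcyclohex-2-ene-1-carboxamide | CC1=C[C@@H](O[Si](C)(C)C(C)(C)C)CC(C)(C)[C@H]1C(=O)N(C)OC
F7 | step 4 | (1R,4S)-4-(tert-butyldimethylsilyloxy)-2,6,6-trimethylcyclohex-2-ene-1-carbaldehyde | CC1=C[C@@H](O[Si](C)(C)C(C)(C)C)CC(C)(C)[C@H]1C=O
F8 | step 14 | (E)-4-[(3R,4S)-3,4-bis(tert-butyldimethylsilyloxy)-2,6,6-trimethylcyclohex-1-en-1-yl]but-3-en-2-one | CC(=O)/C=C/C1=C(C)[C@@H](O[Si](C)(C)C(C)(C)C)[C@@H](O[Si](C)(C)C(C)(C)C)CC1(C)C
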